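**Plan**

1. Numbering (halimane type): ring B = C5(O)–C6–C7–C8(CH3 = C17)–C9–C10; lactone carbonyl = C20; C9 side chain = C11–C12 plus butenolide C13–C16; propanoate = C1–C3; isopropenyl = C4, C18, C19.
2. Retrosynthetic cuts, in order: C4=C18 (methylenation of a C4 methyl ketone); C3 and C4 reconnected as the C3=C4 alkene of a temporary cyclohexene ring A (C1–C5, C10), which hides both the ester and the isopropenyl group and ties C10 to C5; C12–C13 (B-alkyl Suzuki coupling, butenolide brought in as a preformed ring); C8–C9 of ring B (key step); C9–C11, C5–C6 with the lactone C–O bond, and C9–C10.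
3. Enabling feature: C9 is both the α-carbon of the C20 lactone carbonyl and a ring-B atom, and its ring neighbour C8 carries a methyl group. This carbonyl–Cα–C(CH3) array is the retron of a lactone α-radical adding 6-exo to a terminal vinyl group, whose CH2 ends as C17.
4. Forward order: ring A comes with the commercial enone; the lactone ring closes in step 4; ring B closes in step 7, the last ring closure of the route; the butenolide is then attached intact (step 9); ring A is opened by ozonolysis (step 10) and C4 is methylenated (step 11).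
5. Stereochemistry: C10 from a RAMP-hydrazone alkylation; C5 from C10 by stereoconvergent cis-lactonization; C9 from C5 (the tether reaches one face only); C8 from a chair transition state of ring B (equatorial methyl).

Key step: step 7

Remark: 8 (THF solution), 20 and 21 are taken as commercial, and the facial sense of step 2 is assigned from the Enders azaenolate model.

**Step 1**
Reactants: 1 2-methylcyclohex-2-en-1-one; 2 (R)-1-amino-2-(methoxymethyl)pyrrolidine (RAMP)
Product: 3 (E)-RAMP hydrazone of 2-methylcyclohex-2-en-1-one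
Conditions: TsOH·H2O (cat.), cyclohexane, reflux, Dean–Stark
Reagents that add atoms: none
Why: Acid-catalysed condensation of the ketone with the N-amino group (hydrazone formation) should give the E hydrazone with the pyrrolidine turned away from the substituted C2, and no new stereocentre is formed.

**Step 2**
Reactants: 3 RAMP hydrazone; 4 methyl bromoacetate
Product: 6 methyl 2-[(1R,2E)-2-{[(2R)-2-(methoxymethyl)pyrrolidin-1-yl]imino}-3-methylcyclohex-3-en-1-yl]acetate, via lithium azaenolate 5 (not isolated)
Conditions: LiN(iPr)2, THF, 0 °C; then 4, −100 °C to rt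
Reagents that add atoms: none
Why: Enders RAMP-hydrazone alkylation: kinetic deprotonation at the ring CH2 next to C=N gives a chelated azaenolate that the bromoacetate should alkylate on the face left open by the methoxymethyl arm, which sets the 1R centre (C10 of the target), the mirror-image auxiliary giving the antipode.

**Step 3**
Reactants: 6 alkylated RAMP hydrazone
Product: 7 methyl 2-[(1R)-3-methyl-2-oxocyclohex-3-en-1-yl]acetate
Conditions: saturated aq. oxalic acid, Et2O, rt
Reagents that add atoms: water, O
Why: Mild two-phase hydrazone hydrolysis should return the ketone without epimerizing the adjacent stereocentre and without touching the methyl ester or the enone.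

**Step 4**
Reactants: 7 keto ester; 8 but-3-en-1-ylmagnesium bromide
Product: 11 (3aR,7aS)-7a-(but-3-en-1-yl)-7-methyl-3a,4,5,7a-tetrahydro-1-benzofuran-2(3H)-one, via bromomagnesium alkoxides 9 (not isolated), via trans-hydroxy ester 10 (not isolated)
Conditions: anhydrous CeCl3, THF, −78 °C to rt; aq. NH4Cl; then TsOH·H2O (cat.), CH2Cl2, 0 °C, short contact
Reagents that add atoms: none
Why: CeCl3-mediated Grignard 1,2-addition to the enone avoids enolization of C10, and the lactonization that follows is stereoconvergent at C5, because the cis-alkoxide closes by acyl substitution while the trans-hydroxy ester ionizes to the C3–C4–C5 allyl cation that the acetate arm on C10 can trap only on its own face, so the cis-fused γ-lactone should result from either addition mode.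

**Step 5**
Reactants: 11 cis-fused butenyl lactone
Product: 13 (3aS,7aS)-7a-(but-3-en-1-yl)-7-methyl-3-(phenylselanyl)-3a,4,5,7a-tetrahydro-1-benzofuran-2(3H)-one, via lithium enolate 12 (not isolated)
Conditions: LiN(iPr)2, THF, −78 °C; then PhSeBr, −78 °C
Reagents that add atoms: phenylselenyl bromide, Br[Se]c1ccccc1
Why: Selenenylation of the lithium lactone enolate installs the radical leaving group at C9, whose configuration is immaterial because this centre becomes planar again in steps 6 and 7.

**Step 6**
Reactants: 13 α-phenylselanyl lactone; 14 phenyl vinyl sulfoxide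
Product: 17 (3aS,7aS)-7a-(but-3-en-1-yl)-7-methyl-3-(phenylselanyl)-3-[2-(phenylsulfinyl)ethyl]-3a,4,5,7a-tetrahydro-1-benzofuran-2(3H)-one, via lithium enolate 15 (not isolated), via lithiated sulfoxide adduct 16 (not isolated)
Conditions: LiN(SiMe3)2, THF, −78 °C; then 14, −78 to −20 °C; AcOH quench
Reagents that add atoms: none
Why: Michael addition of the selenium-stabilized enolate to phenyl vinyl sulfoxide (a vinyl cation equivalent) should build the fully substituted C9 with a saturated two-carbon arm that later unmasks a vinyl group, the C9 and sulfur epimers being of no consequence.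

**Step 7**
Reactants: 17 selenide with sulfinylethyl arm
Product: 18 tricyclic lactone sulfoxide (5S,8R,9R,10R)
Conditions: Bu3SnH (syringe pump), AIBN (cat.), benzene (high dilution), 80 °C
Reagents that add atoms: none
Why: Bu3Sn• abstracts the PhSe group from C9 to give the tertiary lactone α-radical, which adds to the internal alkene carbon C8 of the butenyl group, and the primary C17 radical so formed takes hydrogen from Bu3SnH to become the C8 methyl group; the closest known reaction type is the reductive tin hydride cyclization of α-halo or α-seleno esters onto alkenes. Ring B (C5, C6, C7, C8, C9, C10) closes in the 6-exo-trig mode across the 1,3-positions of the existing γ-lactone, so the bridged 6-oxabicyclo[3.2.1]octan-7-one core arises directly. C9: the butenyl tether on C5 can reach only the lactone face on which it stands, so the new quaternary centre follows C5 whatever the configuration of the selenide. C8: a chair transition state of ring B with the C20–O bridge diaxial and the CH=CH2 unit pseudo-equatorial, clear of the axial hydrogens on C6 and C10, should lead mainly to the equatorial methyl group. The step needs 6-exo over 7-endo attack and ring closure before hydrogen transfer to C9: 7-endo closure would give a more strained bicyclo[4.2.1] lactone, slow addition keeps the stannane concentration low, and the saturated sulfinylethyl arm offers the C17 radical no alkene for a second cyclization.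

**Step 8**
Reactants: 18 tricyclic lactone sulfoxide
Product: 19 9-vinyl tricyclic lactone (5S,8R,9R,10R)
Conditions: NaHCO3 (solid), toluene, 110 °C
Reagents that add atoms: none
Why: Thermal syn-elimination of the alkyl phenyl sulfoxide (sulfoxide pyrolysis) should unmask the C9 vinyl group (C11=C12) without touching any stereocentre.

**Step 9**
Reactants: 19 9-vinyl tricyclic lactone; 20 9-borabicyclo[3.3.1]nonane (9-BBN); 21 3-bromofuran-2(5H)-one
Product: 23 butenolide-bearing tricyclic lactone (5S,8R,9R,10R), via B-alkyl-9-BBN adduct 22 (not isolated)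
Conditions: 20, THF, 0 °C to rt; then 21, Pd(dppf)Cl2 (cat.), AsPh3, aq. K3PO4, DMF, rt
Reagents that add atoms: none
Why: Anti-Markovnikov hydroboration of the monosubstituted vinyl group by 9-BBN (the trisubstituted ring-A alkene and the lactone react far more slowly) followed by B-alkyl Suzuki–Miyaura coupling with the α-bromobutenolide should join C12 to C13 and bring in the butenolide as an intact ring, room temperature sparing the hindered allylic lactone.

**Step 10**
Reactants: 23 butenolide-bearing tricyclic lactone
Product: 25 methyl 3-[(1R,2R,5S,8R)-5-acetyl-2-methyl-7-oxo-1-[2-(2-oxo-2,5-dihydrofuran-3-yl)ethyl]-6-oxabicyclo[3.2.1]octan-8-yl]propanoate, via methoxy hydroperoxide 24 (not isolated)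
Conditions: O3, CH2Cl2/MeOH, NaHCO3, −78 °C (Sudan red 7B end point); then Ac2O, Et3N, 0 °C to rt
Reagents that add atoms: ozone, [O-][O+]=O; methanol, CO
Why: Criegee ozonolysis of the electron-rich ring-A alkene (the conjugated butenolide alkene reacts much more slowly), with methanol trapping of the carbonyl oxide expected at C3, away from the electron-poor C5–O carbon, and dehydration of the methoxy hydroperoxide, should open ring A to the C3 methyl ester and the C4 methyl ketone in one operation.

**Step 11**
Reactants: 25 keto ester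
Product: 26 methyl 3-[(1R,2R,5S,8R)-2-methyl-7-oxo-1-[2-(2-oxo-2,5-dihydrofuran-3-yl)ethyl]-5-(prop-1-en-2-yl)-6-oxabicyclo[3.2.1]octan-8-yl]propanoate (target)
Conditions: Zn, CH2Br2, TiCl4 (reagent preformed in THF), CH2Cl2, 0 °C to rt
Reagents that add atoms: dibromomethane, BrCBr
Why: Takai–Lombardo methylenation with the non-basic CH2(ZnBr)2/TiCl4 reagent should convert the hindered methyl ketone into the isopropenyl group while the esters, both lactones and the base-sensitive butenolide are left alone.

**Compound list**

1 | 2-methylcyclohex-2-en-1-one | CC1=CCCCC1=O | starting material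
2 | (R)-1-amino-2-(methoxymethyl)pyrrolidine (RAMP) | COC[C@H]1CCCN1N | starting material
3 | (E)-N-[(2R)-2-(methoxymethyl)pyrrolidin-1-yl]-2-methylcyclohex-2-en-1-imine | CC1=CCCC/C1=N\N1CCC[C@@H]1COC | intermediate
4 | methyl bromoacetate | COC(=O)CBr | starting material
5 | lithium azaenolate of 3 (deprotonated at the ring CH2 next to C=N) | CC1=CCCC=C1N([Li])N1CCC[C@@H]1COC | intermediate
6 | methyl 2-[(1R,2E)-2-{[(2R)-2-(methoxymethyl)pyrrolidin-1-yl]imino}-3-methylcyclohex-3-en-1-yl]acetate | COC(=O)C[C@H]1CCC=C(C)/C1=N/N1CCC[C@@H]1COC | intermediate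
7 | methyl 2-[(1R)-3-methyl-2-oxocyclohex-3-en-1-yl]acetate | COC(=O)C[C@H]1CCC=C(C)C1=O | intermediate
8 | but-3-en-1-ylmagnesium bromide | C=CCC[Mg]Br | starting material
9 | bromomagnesium alkoxides (both C2 epimers) of methyl 2-[(1R)-2-(but-3-en-1-yl)-2-hydroxy-3-methylcyclohex-3-en-1-yl]acetate | C=CCCC1(O[Mg]Br)C(C)=CCC[C@@H]1CC(=O)OC | intermediate
10 | methyl 2-[(1R,2R)-2-(but-3-en-1-yl)-2-hydroxy-3-methylcyclohex-3-en-1-yl]acetate (hydroxyl trans to the acetate arm) | C=CCC[C@]1(O)C(C)=CCC[C@@H]1CC(=O)OC | intermediate
11 | (3aR,7aS)-7a-(but-3-en-1-yl)-7-methyl-3a,4,5,7a-tetrahydro-1-benzofuran-2(3H)-one (cis-fused lactone on ring A) | C=CCC[C@]12OC(=O)C[C@H]1CCC=C2C | intermediate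
12 | lithium enolate of 11 | C=CCC[C@]12OC(O[Li])=C[C@H]1CCC=C2C | intermediate
13 | (3aS,7aS)-7a-(but-3-en-1-yl)-7-methyl-3-(phenylselanyl)-3a,4,5,7a-tetrahydro-1-benzofuran-2(3H)-one (C3 epimers) | C=CCC[C@]12OC(=O)C([Se]c3ccccc3)[C@H]1CCC=C2C | intermediate
14 | phenyl vinyl sulfoxide (racemic) | C=CS(=O)c1ccccc1 | starting material
15 | lithium enolate of 13 | C=CCC[C@]12OC(O[Li])=C([Se]c3ccccc3)[C@H]1CCC=C2C | intermediate
16 | lithium α-sulfinyl carbanion from conjugate addition of 15 to 14 | C=CCC[C@]12OC(=O)C(CC([Li])S(=O)c3ccccc3)([Se]c3ccccc3)[C@H]1CCC=C2C | intermediate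
17 | (3aS,7aS)-7a-(but-3-en-1-yl)-7-methyl-3-(phenylselanyl)-3-[2-(phenylsulfinyl)ethyl]-3a,4,5,7a-tetrahydro-1-benzofuran-2(3H)-one (C3 and sulfur epimers) | C=CCC[C@]12OC(=O)C(CCS(=O)c3ccccc3)([Se]c3ccccc3)[C@H]1CCC=C2C | intermediate
18 | (5S,8R,9R,10R)-tricyclic lactone: ring A (C1–C5, C10; C3=C4, 4-methyl) trans-fused to ring B (C5–C10), C20(=O)–O bridge from C9 to C5, 8-methyl equatorial, 9-[2-(phenylsulfinyl)ethyl]; sulfur epimers | C[C@@H]1CC[C@]23OC(=O)[C@@]1(CCS(=O)c1ccccc1)[C@H]2CCC=C3C | intermediate
19 | (5S,8R,9R,10R)-tricyclic lactone as 18 with a vinyl group on C9 | C[C@@H]1CC[C@]23OC(=O)[C@@]1(C=C)[C@H]2CCC=C3C | intermediate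
20 | 9-borabicyclo[3.3.1]nonane (9-BBN) | B1C2CCCC1CCC2 | starting material
21 | 3-bromofuran-2(5H)-one | O=C1OCC=C1Br | starting material
22 | (5S,8R,9R,10R)-tricyclic lactone as 18 with 2-(9-borabicyclo[3.3.1]nonan-9-yl)ethyl on C9 | C[C@@H]1CC[C@]23OC(=O)[C@@]1(CCB1C4CCCC1CCC4)[C@H]2CCC=C3C | intermediate
23 | (5S,8R,9R,10R)-tricyclic lactone as 18 with 2-(2-oxo-2,5-dihydrofuran-3-yl)ethyl on C9 | C[C@@H]1CC[C@]23OC(=O)[C@@]1(CCC1=CCOC1=O)[C@H]2CCC=C3C | intermediate
24 | (1R,2R,5S,8R)-5-acetyl-8-(3-hydroperoxy-3-methoxypropyl)-2-methyl-1-[2-(2-oxo-2,5-dihydrofuran-3-yl)ethyl]-6-oxabicyclo[3.2.1]octan-7-one (epimers at the hydroperoxy carbon) | C[C@@H]1CC[C@]2(C(C)=O)OC(=O)[C@@]1(CCC1=CCOC1=O)[C@H]2CCC(OC)OO | intermediate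
25 | methyl 3-[(1R,2R,5S,8R)-5-acetyl-2-methyl-7-oxo-1-[2-(2-oxo-2,5-dihydrofuran-3-yl)ethyl]-6-oxabicyclo[3.2.1]octan-8-yl]propanoate | C[C@@H]1CC[C@]2(C(C)=O)OC(=O)[C@@]1(CCC1=CCOC1=O)[C@H]2CCC(=O)OC | intermediate
26 | methyl 3-[(1R,2R,5S,8R)-2-methyl-7-oxo-1-[2-(2-oxo-2,5-dihydrofuran-3-yl)ethyl]-5-(prop-1-en-2-yl)-6-oxabicyclo[3.2.1]octan-8-yl]propanoate (CNP0209666.1) | C=C(C)[C@@]12CC[C@@H](C)[C@@](CCC3=CCOC3=O)(C(=O)O1)[C@H]2CCC(=O)OC | target

**Step count and risks**

Total step count: 11. Longest linear sequence: 11 steps (from 1; all other partners are commercial).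

Steps most likely to fail:

Step 7. Hydrogen transfer from the stannane to the C9 radical may outrun ring closure, giving the uncyclized, deselenated lactone, and the chair preference at C8 may be modest, giving methyl epimers. The fallback sets out from 17 and separates ring closure from reduction. Sunlamp irradiation of 17 with (Bu3Sn)2 (10 mol%) in benzene, with no hydrogen donor present, should run a phenylselanyl group-transfer cyclization in which the closed C17 radical is capped by selenium transfer from 17. This gives the C17-phenylselanyl tricyclic lactone F1. Reductive deselenation of F1 with Bu3SnH and AIBN in benzene at 80 °C returns to the route at 18.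

Step 6. Conjugate addition at the hindered, selenium-stabilized enolate carbon may be slow or reversible, and selenium may exchange between enolate and product. The fallback sets out from 13 and replaces the Michael addition by an alkylation. Enolate 15 is treated with 2-chloroethyl phenyl sulfide and NaI in THF/DMPU (episulfonium-assisted substitution) to give the 3-[2-(phenylsulfanyl)ethyl] selenide F2. Tin hydride cyclization of F2 under the conditions of step 7 gives the tricyclic sulfide F3. Oxidation of F3 at sulfur with NaIO4 in MeOH/H2O at 0 °C returns to the route at 18.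

Step 10. The primary ozonide may fragment in the opposite sense (carbonyl oxide on C4), which leaves a C3 aldehyde instead of the ester after the dehydrating work-up, and the butenolide alkene may be over-oxidized if ozone is not stopped at the end point. The fallback sets out from 23 and adjusts the oxidation level stepwise. Ozonolysis in CH2Cl2 without methanol at −78 °C gives the secondary ozonide F4 (not isolated), which forms from either fragmentation sense. PPh3 reduces F4 to the keto aldehyde F5. Pinnick oxidation (NaClO2, NaH2PO4, 2-methylbut-2-ene, t-BuOH/H2O) gives the keto acid F6. Esterification of F6 with TMSCHN2 in MeOH/toluene returns to the route at 25.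

**Further compounds**

F1 | step 7 | tricyclic lactone as 18 with CH2SePh in place of the 8-methyl group (same spatial arrangement; CIP labels 5S,8R,9S,10R) | c1ccccc1[Se]C[C@@H]1CC[C@]23OC(=O)[C@@]1(CCS(=O)c1ccccc1)[C@H]2CCC=C3C
F2 | step 6 | (3aS,7aS)-7a-(but-3-en-1-yl)-7-methyl-3-(phenylselanyl)-3-[2-(phenylsulfanyl)ethyl]-3a,4,5,7a-tetrahydro-1-benzofuran-2(3H)-one (C3 epimers) | C=CCC[C@]12OC(=O)C(CCSc3ccccc3)([Se]c3ccccc3)[C@H]1CCC=C2C
F3 | step 6 | (5S,8R,9R,10R)-tricyclic lactone as 18 with 2-(phenylsulfanyl)ethyl on C9 | C[C@@H]1CC[C@]23OC(=O)[C@@]1(CCSc1ccccc1)[C@H]2CCC=C3C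
F4 | step 10 | secondary ozonide of 23 (1,2,4-trioxolane spanning C3 and C4; epimers at C3 and C4) | C[C@@H]1CC[C@]23OC(=O)[C@@]1(CCC1=CCOC1=O)[C@H]2CCC1OC3(C)OO1
F5 | step 10 | 3-[(1R,2R,5S,8R)-5-acetyl-2-methyl-7-oxo-1-[2-(2-oxo-2,5-dihydrofuran-3-yl)ethyl]-6-oxabicyclo[3.2.1]octan-8-yl]propanal | C[C@@H]1CC[C@]2(C(C)=O)OC(=O)[C@@]1(CCC1=CCOC1=O)[C@H]2CCC=O
F6 | step 10 | 3-[(1R,2R,5S,8R)-5-acetyl-2-methyl-7-oxo-1-[2-(2-oxo-2,5-dihydrofuran-3-yl)ethyl]-6-oxabicyclo[3.2.1]octan-8-yl]propanoic acid | C[C@@H]1CC[C@]2(C(C)=O)OC(=O)[C@@]1(CCC1=CCOC1=O)[C@H]2CCC(=O)O
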